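## Analysis of the target

The target (24) is a cembranolide: a 14-membered carbocycle (C1–C14) bridged across C1 and C3 by a six-membered lactone (C1, C2, C3, O, C17, C15). C16 is the methyl on C15, and C18, C19 and C20 are the methyls on C4, C8 and C12. It carries a tertiary carbinol at C4, a trisubstituted 11,12-epoxide with a quaternary C12, and a tertiary allylic hydroperoxide at C8 beside an (E)-C6=C7 olefin. The seven stereocentres (1R, 3R, 4S, 8S, 11S, 12S, 15S) form three contiguous pairs and one isolated centre: C15/C1 (methyl and ring bond trans on the lactone), C3/C4 (the anti-diol pattern of an (E)-olefin), C11/C12 (the trans-epoxide of an (E)-olefin), and C8 far from all of them. The hydroperoxide does not tolerate low-valent metals, phosphines or strong bases, the epoxide does not tolerate acid, and C15 can epimerise once the lactone exists. The difficulties are the closure of a flexible 14-membered ring, the control of stereocentres in separate parts of that ring, and the late, regio- and face-selective introduction of the O–O unit. The route rests on one relationship: C13 is bonded to the quaternary epoxide carbon C12 and lies two atoms from C1. An epoxy aldehyde at C13 (no α-hydrogen) and an alkenyl nucleophile at C14 therefore close the ring to an allylic alcohol C13(OH)–C14=C1, whose oxygen can carry a propionate and pass C15–C17 to C1 by a [3,3] shift. In addition, C2–C13 with C18–C20 and both (E)-olefins is the carbon chain of (2E,6E)-farnesol (1), so only C1/C14 and C15–C17 have to be added.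

## Retrosynthetic reasoning

**C8–O bond (24 to 23).** The O–O unit is removed first in the retrosynthetic direction, giving lactone 23 with the (E)-C7=C8 olefin of the farnesyl chain. No earlier position is possible, because a hydroperoxide would not survive divalent chromium, amide bases or the diimide step. The forward Schenck ene reaction has to add oxygen at C8 on the correct face and take hydrogen from C6, which moves the olefin to C6=C7.

**Lactone C17–O bond and protecting groups (23 to 21 through 22).** The lactone is opened to the dihydroxy acid 22, and its two hydroxyls are masked as triethylsilyl ethers in 21. An acetonide would be the obvious diol mask, but it would have to be hydrolysed by acid beside the trisubstituted epoxide. Silyl ethers leave with fluoride, which the epoxide tolerates. Lactonisation is placed late so that the epimerisable C15 never meets a strong base as part of a lactone.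

**C13–C14 saturation (21 to 20).** Reintroducing the (E)-C13=C14 olefin gives acid 20, the direct product of a sigmatropic shift. The forward reduction must saturate this 1,2-disubstituted olefin and leave the trisubstituted C7=C8 unit alone.

**C1–C15 bond (20 to 17).** A retro-Ireland–Claisen step cuts C1–C15, reattaches the carboxyl oxygen to C13 and moves the olefin to C14=C1, giving propionate 17. This is the only disconnection that creates C1 and C15 together and ties both to one existing stereocentre (C13). The forward reaction needs a defined ketene acetal geometry and a chair transition state.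

**Ester (17 to 15 and 16).** The propionate is taken off to give the macrocyclic allylic alcohol 15 and propionic anhydride 16.

**C13–C14 bond and the ring (15 to 13).** The ring is opened between C13 and C14, giving the (E)-iodoalkene/epoxy aldehyde 13. The cut is made here, and not at an olefin or next to the lactone, for three reasons: the aldehyde sits on a quaternary carbon and cannot enolise, the alkenyl iodide is stable through many steps, and the carbinol made by ring closure is consumed productively in the next operations. The forward chromium-mediated addition must be intramolecular and should give the 13S carbinol.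

**Epoxy aldehyde (13 to 10 through 12 and 11).** The aldehyde goes back to epoxy alcohol 12 and this to allylic alcohol 11 by a Sharpless epoxidation, which sets C11 and C12 by reagent control. Alcohol 11 comes from the terminal (E)-methyl of 10 by selenium-mediated allylic oxidation. The oxidation is placed after the iodoalkene is in place so that no free hydroxyl meets the zirconium hydride.

**Iodoalkene and C1–C2 bond (10 to 8, 7, 4 and 5).** The (E)-iodoalkene comes from the terminal alkyne 8 (hydrozirconation–iodination). Its diol 7 is cut between C1 and C2 into lithium acetylide 5 and the hydroxy epoxide 6, which is formed in the flask from diol mesylate 4. This adds C1 and C14 in one step and needs no stereocontrol at C2.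

**C3 and C4 (4 to 1 through 3 and 2).** The anti-diol is traced to the (E)-olefin of 1: Sharpless epoxidation gives 2, which fixes C3 and the face of C4. Opening the mesylate 3 at the tertiary carbon with inversion gives the 3R,4S pattern. Both stereocentres thus come from one catalytic step, and the two Sharpless epoxidations of the route (steps 1 and 8) use opposite ligand enantiomers.

## Alternatives that were turned down

**Alternative 1:** C1 is taken from (R)-limonene A1. Its ring olefin is cleaved, so that C1 keeps the isopropenyl group (C15–C17) and carries two arms ending at C3 and C12. Two-directional chain extension gives a bis-allylic diol. The key step is a double Sharpless epoxidation with one tartrate enantiomer, which gives the bis-epoxy diol A2 and sets C3, C4, C11 and C12 together. C3 is set in the configuration that a later lactone-forming epoxide opening would invert.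
- For it: C1 comes from the chiral pool with certainty, four stereocentres arise in one catalytic, reagent-controlled step, and A2 is reached quickly.
- Against it: A2 ends in two nearly equivalent epoxy carbinols (C5 and C10), which must be told apart. The C6–C9 unit with the (E)-C7=C8 olefin still has to be inserted by two C–C bond formations next to epoxides, one of them as a ring closure that is not defined. C15 must be made from the isopropenyl group with only weak acyclic induction.
- Comparison: it is stronger on C1 and on the epoxide stereocentres. The chosen route offers instead a ring closure whose by-product, the C13 carbinol, is used to set C1 and C15 together, and a chain (1) in which the C7=C8 geometry is already present. Its open questions all come after the step that alternative 1 solves.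

**Alternative 2:** The ring is cut between C9 and C10. A C9 allylic phenyl sulfone, deprotonated by a hindered amide base, displaces a C10 triflate of a Sharpless-derived 2,3-epoxy alcohol and gives the macrocyclic sulfone A3, with lactone, epoxide and protected C4 carbinol already in place. The sulfone is removed afterwards.
- For it: alkylation of a sulfone-stabilised carbanion is among the most dependable closures of 14-membered carbocycles, it needs no stereocontrol (the C9 epimers converge), and every stereocentre is set on open-chain material.
- Against it: the base meets a lactone with an acidic C15–H, so epimerisation is possible. The alkylated product still has an acidic C9–H in a 1,3-relation to the epoxide and could close a cyclopropane. Reductive removal of an allylic sulfone beside a lactone and an epoxide risks migration or isomerisation of C7=C8. The open-chain precursor with C1, C15 and the lactone needs a longer, separate sequence. Two steps are spent on an auxiliary group, and the ring closure builds no stereocentre.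
- Comparison: it is stronger in the robustness of the closing bond. The chosen route offers a closure that adds a useful stereocentre, forms the lactone only after all strong bases, and is shorter overall from 1.

**Alternative 3:** The C1–C2 bond is made by a Claisen rearrangement of the 16-membered cyclic enol ether A4, obtained from a macrolactone by carbonyl methylenation. Heating contracts it to the 14-membered ketone A5 with a C3 carbonyl and an isopropenyl group on C1.
- For it: the ring is first closed as an ester, which is the most reliable macrocyclisation. The C–C bond then forms in a unimolecular step without high dilution or stoichiometric metal, and the ketone and the isopropenyl group sit where the lactone atoms are needed.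
- Against it: methylenation of a lactone carbonyl beside the quaternary C4 and near an epoxide is demanding. The face of C1 is decided by the conformation of a 16-membered transition state, with only remote centres to guide it. After the key step the C3 ketone must still be reduced to 3R beside a quaternary centre, and C15 must be set on an exocyclic isopropenyl group, so two stereocentres remain without a strong control element.
- Comparison: it is stronger in the ring-forming event. The chosen route sets C3/C4 by reagent control at the start, sets C1 and C15 in one step from a defined carbinol, and needs fewer steps after ring closure.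

Key step: step 10

Remark: locants are those defined in the analysis; CIP descriptors at C12 (and at C1 in 20) change with the neighbouring groups in some intermediates, although the arrangement in space stays that of the target.

Assumption: commercial (2E,6E)-farnesol is used as the pure isomer, and the Sharpless epoxidation follows its usual face rule (L-(+)-tartrate gives the 2S epoxy alcohol from an (E)-allylic alcohol).

## Route

Step 1
Reactants: 1 (2E,6E)-farnesol
Product: 2 (2R,3R)-2,3-epoxyfarnesol
Conditions: Ti(OiPr)4 (0.05 equiv), D-(−)-diethyl tartrate (0.06 equiv), t-BuOOH (decane), 4 Å MS, CH2Cl2, −20 °C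
Reagents that add atoms: tert-butyl hydroperoxide, CC(C)(C)OO
Why: Sharpless asymmetric epoxidation; only the allylic alcohol olefin is oxidised, and the D-(−)-tartrate face rule sets C3 (R) and the oxirane face at C4, which step 3 inverts.

Step 2
Reactants: 2 (2R,3R)-2,3-epoxyfarnesol
Product: 3 (2R,3R)-2,3-epoxyfarnesyl methanesulfonate
Conditions: MeSO2Cl, Et3N, CH2Cl2, −20 °C
Reagents that add atoms: methanesulfonyl chloride, CS(=O)(=O)Cl
Why: O-sulfonylation of a primary alcohol; the low temperature keeps chloride from displacing the sulfonate or opening the oxirane.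

Step 3
Reactants: 3 (2R,3R)-2,3-epoxyfarnesyl methanesulfonate
Product: 4 (2R,3S,6E)-2,3-dihydroxy-3,7,11-trimethyldodeca-6,10-dien-1-yl methanesulfonate
Conditions: HClO4 (aq., 0.1 equiv), THF–H2O, 0 °C
Reagents that add atoms: water, O
Why: Acid-catalysed epoxide hydrolysis; water enters at the tertiary carbon (C4) anti to the leaving oxygen, with inversion, because the CH2OMs group disfavours charge at C3, so the anti 3R,4S diol should result; the remote olefins have no low-strain cyclisation mode onto C4.

Step 4
Reactants: 4 (2R,3S,6E)-2,3-dihydroxy-3,7,11-trimethyldodeca-6,10-dien-1-yl methanesulfonate; 5 lithium acetylide–ethylenediamine complex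
Product: 7 (4R,5S,8E)-5,9,13-trimethyltetradeca-8,12-dien-1-yne-4,5-diol, via hydroxy epoxide 6 (not isolated)
Conditions: 5 (4 equiv), DMSO, 10 → 25 °C; aqueous work-up
Reagents that add atoms: none
Why: The C3 alkoxide displaces the neighbouring mesylate (3-exo-tet, C3 untouched) and the acetylide opens the terminal oxirane at the unsubstituted C2 (epoxide alkynylation, C1–C2 bond); a reversible Payne shift of the tertiary alkoxide does no harm, because only the terminal oxirane is consumed.

Step 5
Reactants: 7 (4R,5S,8E)-5,9,13-trimethyltetradeca-8,12-dien-1-yne-4,5-diol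
Product: 8 (4R,5S,8E)-5,9,13-trimethyl-4,5-bis(triethylsilyloxy)tetradeca-8,12-dien-1-yne
Conditions: Et3SiOTf (2.5 equiv), 2,6-lutidine, CH2Cl2, −78 → 0 °C
Reagents that add atoms: triethylsilyl trifluoromethanesulfonate, CC[Si](CC)(CC)OS(=O)(=O)C(F)(F)F
Why: Silyl triflate silylation reaches the tertiary C4 hydroxyl as well as the secondary one; two fluoride-labile ethers are used because the diol must later be freed without acid beside the 11,12-epoxide.

Step 6
Reactants: 8 (4R,5S,8E)-5,9,13-trimethyl-4,5-bis(triethylsilyloxy)tetradeca-8,12-dien-1-yne
Product: 10 (1E,4R,5S,8E)-1-iodo-5,9,13-trimethyl-4,5-bis(triethylsilyloxy)tetradeca-1,8,12-triene, via alkenylzirconocene chloride 9 (not isolated)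
Conditions: Cp2Zr(H)Cl (1.5 equiv), THF, 25 °C, dark; then I2, 0 °C
Reagents that add atoms: iodine, II
Why: Hydrozirconation–iodination; syn addition of Zr–H puts zirconium on the terminal carbon and iodinolysis with retention gives the (E)-iodoalkene, while the trisubstituted olefins do not react under these conditions.

Step 7
Reactants: 10 (1E,4R,5S,8E)-1-iodo-5,9,13-trimethyl-4,5-bis(triethylsilyloxy)tetradeca-1,8,12-triene
Product: 11 (2E,6E,10S,11R,13E)-14-iodo-2,6,10-trimethyl-10,11-bis(triethylsilyloxy)tetradeca-2,6,13-trien-1-ol
Conditions: SeO2 (0.3 equiv), t-BuOOH, salicylic acid (0.1 equiv), CH2Cl2, 0 → 25 °C, partial conversion with recovery of 10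
Reagents that add atoms: tert-butyl hydroperoxide (oxygen passed on through SeO2), CC(C)(C)OO
Why: Selenium dioxide allylic oxidation (ene reaction, then [2,3] shift) attacks the terminal isopropylidene group at its (E)-methyl faster than the internal C7=C8 unit and gives the (E)-allylic alcohol; the iodoalkene is too electron-poor to react.

Step 8
Reactants: 11 (2E,6E,10S,11R,13E)-14-iodo-2,6,10-trimethyl-10,11-bis(triethylsilyloxy)tetradeca-2,6,13-trien-1-ol
Product: 12 [(2S,3S)-3-[(3E,7S,8R,10E)-11-iodo-3,7-dimethyl-7,8-bis(triethylsilyloxy)undeca-3,10-dien-1-yl]-2-methyloxiran-2-yl]methanol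
Conditions: Ti(OiPr)4 (0.1 equiv), L-(+)-diethyl tartrate (0.12 equiv), t-BuOOH (decane), 4 Å MS, CH2Cl2, −20 °C
Reagents that add atoms: tert-butyl hydroperoxide, CC(C)(C)OO
Why: Sharpless asymmetric epoxidation of an (E)-2-methylallylic alcohol; the L-(+)-tartrate face rule gives the 11S,12S oxirane by reagent control, independent of the remote C3/C4 centres.

Step 9
Reactants: 12 [(2S,3S)-3-[(3E,7S,8R,10E)-11-iodo-3,7-dimethyl-7,8-bis(triethylsilyloxy)undeca-3,10-dien-1-yl]-2-methyloxiran-2-yl]methanol
Product: 13 (2R,3S)-3-[(3E,7S,8R,10E)-11-iodo-3,7-dimethyl-7,8-bis(triethylsilyloxy)undeca-3,10-dien-1-yl]-2-methyloxirane-2-carbaldehyde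
Conditions: Dess–Martin periodinane, NaHCO3, CH2Cl2, 0 → 25 °C
Reagents that add atoms: none
Why: Dess–Martin oxidation of a primary epoxy alcohol under buffered conditions; the aldehyde sits on a quaternary carbon and cannot enolise or epimerise.

Step 10
Reactants: 13 (2R,3S)-3-[(3E,7S,8R,10E)-11-iodo-3,7-dimethyl-7,8-bis(triethylsilyloxy)undeca-3,10-dien-1-yl]-2-methyloxirane-2-carbaldehyde
Product: 15 (3R,4S,7E,11S,12S,13S,14E)-11,12-epoxy-4,8,12-trimethyl-3,4-bis(triethylsilyloxy)cyclotetradeca-7,14-dien-13-ol (target locants; C14=C1), via alkenylchromium dichloride 14 (not isolated)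
Conditions: CrCl2 (10 equiv), NiCl2 (0.1 equiv), degassed DMSO–THF, 0.002 M, syringe-pump addition of 13, 25 °C; aqueous work-up
Reagents that add atoms: none
Why: Nozaki–Hiyama–Kishi reaction in its macrocyclising form: NiCl2 is reduced by CrCl2 to zerovalent nickel, which inserts into the C14–I bond with retention of the (E)-geometry; the alkenyl group passes to trivalent chromium, and the alkenylchromium 14, nucleophilic only towards aldehydes, adds to the C13 carbonyl. The ring closes in the 14-exo-trig mode, with the carbonyl oxygen left outside the new ring as the chromium alkoxide. The closest known reaction type is the chromium-mediated macrocyclisation of (E)-iodoalkenyl aldehydes to ten- to sixteen-membered allylic alcohols. C13 is the only new stereocentre: with the carbonyl bisecting the oxirane and the alkenyl group entering anti to the C12–O bond (Felkin–Anh), the erythro adduct with 13S configuration is expected, although the conformation of the closing ring also has a say. Chemoselectivity for the aldehyde over the oxirane, the silyl ethers and the trisubstituted olefin is needed and is normal for organochromium reagents; the quaternary C12 rules out enolisation, and high dilution with slow addition keeps the reaction intramolecular. The 13S carbinol is required because its oxygen later hands C15 to the matching face of C1.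

Step 11
Reactants: 15 (3R,4S,7E,11S,12S,13S,14E)-11,12-epoxy-4,8,12-trimethyl-3,4-bis(triethylsilyloxy)cyclotetradeca-7,14-dien-13-ol; 16 propionic anhydride
Product: 17 (3R,4S,7E,11S,12R,13S,14E)-11,12-epoxy-4,8,12-trimethyl-3,4-bis(triethylsilyloxy)cyclotetradeca-7,14-dien-13-yl propanoate (same arrangement in space as 15)
Conditions: 16, Et3N, DMAP (0.1 equiv), CH2Cl2, 0 → 25 °C
Reagents that add atoms: none
Why: DMAP-catalysed acylation of the only free hydroxyl, with retention at C13.

Step 12
Reactants: 17 (3R,4S,7E,11S,12R,13S,14E)-11,12-epoxy-4,8,12-trimethyl-3,4-bis(triethylsilyloxy)cyclotetradeca-7,14-dien-13-yl propanoate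
Product: 20 (2S)-2-[(1S,3R,4S,7E,11S,12S,13E)-11,12-epoxy-4,8,12-trimethyl-3,4-bis(triethylsilyloxy)cyclotetradeca-7,13-dien-1-yl]propanoic acid (C1 in space as in the target), via silyl ketene acetal 18 (not isolated), via trimethylsilyl ester 19 (not isolated)
Conditions: LiN(i-Pr)2 (1.5 equiv), THF, −78 °C; Me3SiCl, −78 → 25 °C, then 50 °C; pH 7 buffer–MeOH work-up; acid taken on at once as its triethylammonium salt
Reagents that add atoms: none
Why: Ireland–Claisen rearrangement; kinetic enolisation in THF without a polar cosolvent gives the ketene acetal with methyl trans to OSiMe3, and a chair transition state with C12 pseudo-equatorial passes C15 suprafacially from the C13–O face to C1, which sets C1 and the anti-related C15 (15S) from the 13S centre. The new C13=C14 olefin is removed in the next step, and the acid is not stored because the oxirane is now allylic.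

Step 13
Reactants: 20 (2S)-2-[(1S,3R,4S,7E,11S,12S,13E)-11,12-epoxy-4,8,12-trimethyl-3,4-bis(triethylsilyloxy)cyclotetradeca-7,13-dien-1-yl]propanoic acid
Product: 21 (2S)-2-[(1R,3R,4S,7E,11S,12S)-11,12-epoxy-4,8,12-trimethyl-3,4-bis(triethylsilyloxy)cyclotetradec-7-en-1-yl]propanoic acid
Conditions: 2-nitrobenzenesulfonohydrazide (excess), Et3N, CH2Cl2, 25 °C
Reagents that add atoms: none
Why: Diimide reduction; concerted syn transfer of H2 is faster to the 1,2-disubstituted C13=C14 olefin than to the trisubstituted C7=C8 olefin and leaves the oxirane, the silyl ethers and the carboxylate untouched.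

Step 14
Reactants: 21 (2S)-2-[(1R,3R,4S,7E,11S,12S)-11,12-epoxy-4,8,12-trimethyl-3,4-bis(triethylsilyloxy)cyclotetradec-7-en-1-yl]propanoic acid
Product: 23 (1R,3R,4S,7E,11S,12S,15S)-11,12-epoxy-4-hydroxycembr-7-en-17,3-olide, via dihydroxy acid 22 (not isolated)
Conditions: Bu4NF (4 equiv), THF, 0 → 25 °C; aq. NH4Cl work-up; crude 22: 1-ethyl-3-(3-dimethylaminopropyl)carbodiimide hydrochloride, DMAP (0.2 equiv), CH2Cl2, 0 → 25 °C
Reagents that add atoms: none
Why: Fluoride desilylation spares the acid-labile oxirane, and carbodiimide lactonisation (Steglich type) closes the six-membered ring on the secondary C3 hydroxyl, while the tertiary C4 hydroxyl does not compete; no stereocentre is touched.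

Step 15
Reactants: 23 (1R,3R,4S,7E,11S,12S,15S)-11,12-epoxy-4-hydroxycembr-7-en-17,3-olide
Product: 24 (1R,3R,4S,6E,8S,11S,12S,15S)-11,12-epoxy-8-hydroperoxy-4-hydroxycembr-6-en-17,3-olide (target)
Conditions: O2, tetraphenylporphyrin (1 mol %), visible light, CH2Cl2, −20 °C
Reagents that add atoms: oxygen, O=O
Why: Schenck ene reaction of singlet oxygen with the only electron-rich olefin; abstraction from C6, which lies on the more substituted side of C7=C8, places the hydroperoxide on C8 and forms the (E)-C6=C7 olefin, and the face of attack (8S needed) is set by peripheral approach to the ring olefin, possibly helped by the C4 hydroxyl.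

## Compound list

1 | (2E,6E)-farnesol | OC/C=C(C)/CC/C=C(C)/CCC=C(C)C | starting material
2 | (2R,3R)-2,3-epoxyfarnesol | OC[C@H]1O[C@]1(C)CC/C=C(C)/CCC=C(C)C | intermediate
3 | (2R,3R)-2,3-epoxyfarnesyl methanesulfonate | CS(=O)(=O)OC[C@H]1O[C@]1(C)CC/C=C(C)/CCC=C(C)C | intermediate
4 | (2R,3S,6E)-2,3-dihydroxy-3,7,11-trimethyldodeca-6,10-dien-1-yl methanesulfonate | CS(=O)(=O)OC[C@@H](O)[C@@](C)(O)CC/C=C(C)/CCC=C(C)C | intermediate
5 | lithium acetylide–ethylenediamine complex | [Li+].[C-]#C.NCCN | starting material
6 | (2S,5E)-6,10-dimethyl-2-[(2R)-oxiran-2-yl]undeca-5,9-dien-2-ol (hydroxy epoxide, not isolated) | C1O[C@H]1[C@@](C)(O)CC/C=C(C)/CCC=C(C)C | intermediate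
7 | (4R,5S,8E)-5,9,13-trimethyltetradeca-8,12-dien-1-yne-4,5-diol | C#CC[C@@H](O)[C@@](C)(O)CC/C=C(C)/CCC=C(C)C | intermediate
8 | (4R,5S,8E)-5,9,13-trimethyl-4,5-bis(triethylsilyloxy)tetradeca-8,12-dien-1-yne | C#CC[C@@H](O[Si](CC)(CC)CC)[C@@](C)(O[Si](CC)(CC)CC)CC/C=C(C)/CCC=C(C)C | intermediate
9 | (E)-alkenylzirconocene chloride from 8 (cyclopentadienyl rings drawn σ-bonded; not isolated) | Cl[Zr](C1C=CC=C1)(C1C=CC=C1)/C=C/C[C@@H](O[Si](CC)(CC)CC)[C@@](C)(O[Si](CC)(CC)CC)CC/C=C(C)/CCC=C(C)C | intermediate
10 | (1E,4R,5S,8E)-1-iodo-5,9,13-trimethyl-4,5-bis(triethylsilyloxy)tetradeca-1,8,12-triene | I/C=C/C[C@@H](O[Si](CC)(CC)CC)[C@@](C)(O[Si](CC)(CC)CC)CC/C=C(C)/CCC=C(C)C | intermediate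
11 | (2E,6E,10S,11R,13E)-14-iodo-2,6,10-trimethyl-10,11-bis(triethylsilyloxy)tetradeca-2,6,13-trien-1-ol | I/C=C/C[C@@H](O[Si](CC)(CC)CC)[C@@](C)(O[Si](CC)(CC)CC)CC/C=C(C)/CC/C=C(C)/CO | intermediate
12 | [(2S,3S)-3-[(3E,7S,8R,10E)-11-iodo-3,7-dimethyl-7,8-bis(triethylsilyloxy)undeca-3,10-dien-1-yl]-2-methyloxiran-2-yl]methanol | I/C=C/C[C@@H](O[Si](CC)(CC)CC)[C@@](C)(O[Si](CC)(CC)CC)CC/C=C(C)/CC[C@@H]1O[C@@]1(C)CO | intermediate
13 | (2R,3S)-3-[(3E,7S,8R,10E)-11-iodo-3,7-dimethyl-7,8-bis(triethylsilyloxy)undeca-3,10-dien-1-yl]-2-methyloxirane-2-carbaldehyde | I/C=C/C[C@@H](O[Si](CC)(CC)CC)[C@@](C)(O[Si](CC)(CC)CC)CC/C=C(C)/CC[C@@H]1O[C@@]1(C)C=O | intermediate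
14 | (E)-alkenylchromium dichloride from 13 (trivalent chromium; not isolated) | Cl[Cr](Cl)/C=C/C[C@@H](O[Si](CC)(CC)CC)[C@@](C)(O[Si](CC)(CC)CC)CC/C=C(C)/CC[C@@H]1O[C@@]1(C)C=O | intermediate
15 | (3R,4S,7E,11S,12S,13S,14E)-11,12-epoxy-4,8,12-trimethyl-3,4-bis(triethylsilyloxy)cyclotetradeca-7,14-dien-13-ol (target locants; C14=C1) | O[C@H]1/C=C/C[C@@H](O[Si](CC)(CC)CC)[C@@](C)(O[Si](CC)(CC)CC)CC/C=C(C)/CC[C@@H]2O[C@@]12C | intermediate
16 | propionic anhydride | CCC(=O)OC(=O)CC | starting material
17 | (3R,4S,7E,11S,12R,13S,14E)-11,12-epoxy-4,8,12-trimethyl-3,4-bis(triethylsilyloxy)cyclotetradeca-7,14-dien-13-yl propanoate | CCC(=O)O[C@H]1/C=C/C[C@@H](O[Si](CC)(CC)CC)[C@@](C)(O[Si](CC)(CC)CC)CC/C=C(C)/CC[C@@H]2O[C@@]12C | intermediate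
18 | (E)-silyl ketene acetal of 17 (methyl trans to OSiMe3; not isolated) | C/C=C(/O[Si](C)(C)C)O[C@H]1/C=C/C[C@@H](O[Si](CC)(CC)CC)[C@@](C)(O[Si](CC)(CC)CC)CC/C=C(C)/CC[C@@H]2O[C@@]12C | intermediate
19 | trimethylsilyl ester of 20 (not isolated) | C[C@H](C(=O)O[Si](C)(C)C)[C@@H]1/C=C/[C@]2(C)O[C@H]2CC/C(C)=C/CC[C@](C)(O[Si](CC)(CC)CC)[C@H](O[Si](CC)(CC)CC)C1 | intermediate
20 | (2S)-2-[(1S,3R,4S,7E,11S,12S,13E)-11,12-epoxy-4,8,12-trimethyl-3,4-bis(triethylsilyloxy)cyclotetradeca-7,13-dien-1-yl]propanoic acid | C[C@H](C(=O)O)[C@@H]1/C=C/[C@]2(C)O[C@H]2CC/C(C)=C/CC[C@](C)(O[Si](CC)(CC)CC)[C@H](O[Si](CC)(CC)CC)C1 | intermediate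
21 | (2S)-2-[(1R,3R,4S,7E,11S,12S)-11,12-epoxy-4,8,12-trimethyl-3,4-bis(triethylsilyloxy)cyclotetradec-7-en-1-yl]propanoic acid | C[C@H](C(=O)O)[C@@H]1CC[C@]2(C)O[C@H]2CC/C(C)=C/CC[C@](C)(O[Si](CC)(CC)CC)[C@H](O[Si](CC)(CC)CC)C1 | intermediate
22 | (2S)-2-[(1R,3R,4S,7E,11S,12S)-11,12-epoxy-3,4-dihydroxy-4,8,12-trimethylcyclotetradec-7-en-1-yl]propanoic acid (not isolated) | C[C@H](C(=O)O)[C@@H]1CC[C@]2(C)O[C@H]2CC/C(C)=C/CC[C@](C)(O)[C@H](O)C1 | intermediate
23 | (1R,3R,4S,7E,11S,12S,15S)-11,12-epoxy-4-hydroxycembr-7-en-17,3-olide | C[C@@H]1C(=O)O[C@@H]2C[C@H]1CC[C@]1(C)O[C@H]1CC/C(C)=C/CC[C@]2(C)O | intermediate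
24 | (1R,3R,4S,6E,8S,11S,12S,15S)-11,12-epoxy-8-hydroperoxy-4-hydroxycembr-6-en-17,3-olide | C[C@@H]1C(=O)O[C@@H]2C[C@H]1CC[C@]1(C)O[C@H]1CC[C@](C)(OO)/C=C/C[C@]2(C)O | target

## Step count and least certain steps

Total step count: 15. Longest linear sequence: 15 steps, from 1 to 24; 5 and 16 are commercial.

**Step 10 (key step).** The most likely failure is poor facial selectivity at C13, because the conformation of the closing 14-membered ring can override the Felkin–Anh preference. Less likely are single-electron reduction of the epoxy aldehyde by divalent chromium and intermolecular coupling at insufficient dilution. Fallback: the stereocentre is reset by substrate-controlled reduction in place of the ring-closing addition. Setting out from 13, the cyclisation is taken through with whatever epimer mixture forms, including the (13R)-alcohol F1. Dess–Martin oxidation converges all material on the epoxy enone F2. Reduction with Zn(BH4)2 in ether at low temperature, where zinc bridges the oxirane and carbonyl oxygens and hydride enters from the open face, should give the erythro 13S alcohol. The route is rejoined at 15.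

**Step 12.** Three processes can spoil the outcome: loss of ketene acetal geometry during enolisation, a boat-like transition state imposed by the ring (either would invert C15 relative to C1), and rotation about C12–C13 that places C12 axial (this would send C15 to the other face of C1). Ketene loss from the ester enolate is a further risk. Fallback: C15 is decoupled from the rearrangement. Setting out from 15, acetylation gives the acetate F3, whose Ireland–Claisen rearrangement has no enolate geometry to control and gives the acid F4 with C1 set. Diimide reduction gives F5, and Bu4NF followed by carbodiimide lactonisation gives the nor-methyl lactone F6. Its dianion (LiN(i-Pr)2, 2.2 equiv) is methylated with methyl iodide anti to the C1–C14 bond, which gives the trans 15S arrangement. The route is rejoined at 23.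

**Step 13.** The reduction may be incomplete or unselective. C13=C14 is flanked by the quaternary C12 and the branched C1, which slows diimide and narrows its preference over the trisubstituted C7=C8 olefin. Fallback: selectivity is taken from proximity and no longer from substitution. Setting out from 20, a carboxylate-directed hydrogenation with [Rh(C7H8)(Ph2P(CH2)4PPh2)]BF4 and H2 in CH2Cl2 delivers hydrogen to the olefin that lies three bonds from the acid. The route is rejoined at 21, and no new compound arises.

**Step 15.** Two processes compete with the wanted one: hydrogen abstraction from the C19 methyl in place of C6 (both lie on the more substituted side of the olefin), and attack on the wrong face of the ring olefin, which gives the C8 epimer. Fallback: the oxygenation is moved before lactone closure, onto a macrocycle of different shape. Setting out from 21, photooxygenation under the same conditions, now steered by the two silyl ethers and without the lactone bridge, gives the hydroperoxy acid F7 after separation from its isomers. Bu4NF frees the dihydroxy hydroperoxy acid F8, and carbodiimide lactonisation, expected to outrun acylation of the hydroperoxide, closes the lactone. The route is rejoined at 24.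

## Further compounds

F1 | step 10 | (3R,4S,7E,11S,12S,13R,14E)-11,12-epoxy-4,8,12-trimethyl-3,4-bis(triethylsilyloxy)cyclotetradeca-7,14-dien-13-ol (13-epimer of 15) | O[C@@H]1/C=C/C[C@@H](O[Si](CC)(CC)CC)[C@@](C)(O[Si](CC)(CC)CC)CC/C=C(C)/CC[C@@H]2O[C@@]12C
F2 | step 10 | (3R,4S,7E,11S,12R,14E)-11,12-epoxy-4,8,12-trimethyl-3,4-bis(triethylsilyloxy)cyclotetradeca-7,14-dien-13-one | O=C1/C=C/C[C@@H](O[Si](CC)(CC)CC)[C@@](C)(O[Si](CC)(CC)CC)CC/C=C(C)/CC[C@@H]2O[C@@]12C
F3 | step 12 | acetate of 15 | CC(=O)O[C@H]1/C=C/C[C@@H](O[Si](CC)(CC)CC)[C@@](C)(O[Si](CC)(CC)CC)CC/C=C(C)/CC[C@@H]2O[C@@]12C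
F4 | step 12 | 2-[(7E,13E)-11,12-epoxy-4,8,12-trimethyl-3,4-bis(triethylsilyloxy)cyclotetradeca-7,13-dien-1-yl]acetic acid (ring centres as in 20) | OC(=O)C[C@@H]1/C=C/[C@]2(C)O[C@H]2CC/C(C)=C/CC[C@](C)(O[Si](CC)(CC)CC)[C@H](O[Si](CC)(CC)CC)C1
F5 | step 12 | 2-[(7E)-11,12-epoxy-4,8,12-trimethyl-3,4-bis(triethylsilyloxy)cyclotetradec-7-en-1-yl]acetic acid (ring centres as in 21) | OC(=O)C[C@@H]1CC[C@]2(C)O[C@H]2CC/C(C)=C/CC[C@](C)(O[Si](CC)(CC)CC)[C@H](O[Si](CC)(CC)CC)C1
F6 | step 12 | 16-nor analogue of 23 (lactone without the C15 methyl) | C1C(=O)O[C@@H]2C[C@H]1CC[C@]1(C)O[C@H]1CC/C(C)=C/CC[C@]2(C)O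
F0 | step 13 | none | none
F7 | step 15 | (2S)-2-[(6E,8S)-11,12-epoxy-8-hydroperoxy-4,8,12-trimethyl-3,4-bis(triethylsilyloxy)cyclotetradec-6-en-1-yl]propanoic acid (other centres as in 21) | C[C@H](C(=O)O)[C@@H]1CC[C@]2(C)O[C@H]2CC[C@](C)(OO)/C=C/C[C@](C)(O[Si](CC)(CC)CC)[C@H](O[Si](CC)(CC)CC)C1
F8 | step 15 | (2S)-2-[(6E,8S)-11,12-epoxy-8-hydroperoxy-3,4-dihydroxy-4,8,12-trimethylcyclotetradec-6-en-1-yl]propanoic acid (other centres as in 22) | C[C@H](C(=O)O)[C@@H]1CC[C@]2(C)O[C@H]2CC[C@](C)(OO)/C=C/C[C@](C)(O)[C@H](O)C1
A1 | alternative 1 | (R)-limonene | CC1=CC[C@@H](CC1)C(C)=C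
A2 | alternative 1 | bis-epoxy diol (3,4- and 11,12-epoxides, C5 and C10 carbinols) | CC(=C)[C@@H](C[C@@H]1O[C@@]1(C)CO)CC[C@]1(C)O[C@H]1CO
A3 | alternative 2 | macrocyclic lactone with C9 phenyl sulfone and C4 triethylsilyl ether | C[C@@H]1C(=O)O[C@@H]2C[C@H]1CC[C@]1(C)O[C@H]1CC(S(=O)(=O)c1ccccc1)/C(C)=C/CC[C@]2(C)O[Si](CC)(CC)CC
A4 | alternative 3 | sixteen-membered 2-methylene oxacycle (cyclic allyl vinyl ether) | C=C1OC/C(C)=C/CC[C@]2(C)O[C@H]2CC/C(C)=C/CC[C@]1(C)O[Si](CC)(CC)CC
A5 | alternative 3 | 14-membered C3 ketone with C1 isopropenyl group | CC(=C)[C@@H]1CC[C@]2(C)O[C@H]2CC/C(C)=C/CC[C@](C)(O[Si](CC)(CC)CC)C(=O)C1
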